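Take a neighbour charged with a quarter of this flask's solid substrate, 2.5 mM, and ask of both flasks what part of the charge the reagent reaches before step 3 consumes it.

solid substrate 10 mM; reagent 12.0 mM; time 6.0 h

    solid substrate ⇌ dissolved substrate, rate k1*(cs1 - [dissolved substrate]) while solid is left; crystals form when [dissolved substrate] > cs1 (cs1 = 0.95 mM, k1 = 0.17 min⁻¹)
    dissolved substrate + reagent → target (k2 = 11 M⁻¹ min⁻¹)
    reagent → side product (k3 = 0.15 min⁻¹)
    solid product ⇌ target, rate k4*(cs4 - [target]) while solid is left; crystals form when [target] > cs4 (cs4 = 1.4 mM, k4 = 5.1 min⁻¹)
    target ⇌ isomer of the product (K5 = 3.0, k5 = 0.046 min⁻¹)

1. which holds at 6.0 h: what has brought the reaction to rest, or that it has not come to rest (for what has run out or reacted, a solid counts together with what of it has only dissolved) (it is still moving / the reagent has run out first / all of the solid substrate has reacted / forward and back rates have come level)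
2. part of the solid substrate that has turned into other species by 6.0 h (what has only dissolved does not count)
3. how much isomer of the product there is at 6.0 h, in percent of the solid substrate charged

- amounts and yields of target count solid product too
- given per volume of solution although it is solid: solid substrate, solid product
- at the start none of the solid substrate is in solution
- what has only dissolved of solid substrate counts as not reacted
- the reaction counts as stopped when no species that holds the solid substrate changes by six tenths of a point or more over the second half of the time
- run time (flask): 6.0 h

Compare first the two paths of the reagent in the flask: step 2 would overtake step 3 at a dissolved substrate of 136% of the charge, but saturation stands at 9.50%, so the crossing lies out of reach and the selectivity factor at saturation is 0.0697. Multiply it by the reagent charge per substrate charge to get 8.36%, my figure for a solution saturated from the first minute. Correct for the solution starting empty, filling at 0.17 min⁻¹ while the reagent decays at 0.15 min⁻¹: the factor k1/(k1+k3) lowers my figure to 4.44%.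

That link is weak, because step 2 itself drains dissolved substrate at 0.132 min⁻¹ at the start, a rate of the same size as 0.17 min⁻¹. Reforge it by adding this drain to the denominator, taken at half its starting value: the reagent's half-life of 4.62 min nearly coincides with the peak of step 2 at 4.46 min. This gives my capture share, the part of the charge converted before the reagent is consumed, 3.68%.

Since 3.68% is less than the 14.0% at which target crystallises, and step 5 relaxes in 0.188 h, much shorter than 6.0 h, commit to 75.0% of it as isomer of the product, 2.76% of the charge, and expect the reagent, though charged above the solid substrate, to be the first charge lost, since 6.0 h holds 77.9 of its half-lives by step 3.

The forecast gives the reagent has run out first, 3.6% and 2.7%, slightly below my share, holding the reagent's loss “far faster than it can react with the slowly dissolving, sparingly soluble substrate”.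

The flask gives the reagent has run out first, 3.71% and 2.78%. At 6.00 h, 0% of the reagent is left in this flask. The capture share of 3.68% lies 0.030 percentage points below the conversion of this flask. Carried to the neighbour with 2.5 mM of solid substrate, where the reagent and the rate constants are held, the share scales inversely with the charge to 14.7%, and that neighbour gives 14.8%.

(Its constants were set for the occasion.)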